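## The problem

Ring numbering of the target **8**: C1 is the quaternary ring carbon that carries the two (E)‑feruloyl groups, C2 is the CH that carries the 3,4‑dimethoxyphenyl group (the only stereocentre, R), C3=C4 is the ring alkene, and C5 and C6 are CH2.

- **8** is a cyclohex‑3‑ene whose C1 is the central carbon of a curcumin unit. C2, next to it, is benzylic and allylic.
- The hard bond is C1–C2. It joins a fully substituted 1,3‑diketone carbon to a tertiary benzylic carbon, inside a six‑membered ring whose other atoms (C3=C4, C5, C6) carry no functional group.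
- C2 is the only stereocentre, so nothing in the molecule can control it. The two acyl groups on C1 are identical, so C1 offers no diastereotopic handle, and the configuration must come from a catalyst acting directly at C2.
- Sensitive groups:
  - the 2,2‑disubstituted 1,3‑diketone cannot enolise and is open to retro‑Claisen cleavage by hydroxide or alkoxide;
  - both enones are Michael acceptors;
  - both phenols are free;
  - C2–H is benzylic and allylic, so migration of C3=C4 towards the aryl ring would erase the stereocentre;
  - C1–C2 is a donor–acceptor σ‑bond that strong acids can ionise.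
- The feature that opens the problem is C3, an unsubstituted sp2 CH between C2 and C4. With a formyl group imagined on C3:
  - C3=C4 becomes the enal of an intramolecular aldol condensation (C3 nucleophile, C4 aldehyde carbon);
  - C2 becomes the β‑carbon of a cinnamaldehyde;
  - C1, a 1,3‑diketone carbon, is the Michael donor for it.
- The six ring atoms then fall apart into three achiral commercial pieces: C1 is C4 of curcumin, C6–C5–C4 is acrolein, and C2–C3 (plus CHO) is 3,4‑dimethoxycinnamaldehyde. The price is one carbon, excised at the end as CO.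

## Retrosynthesis

**8 ⇒ 7.** No skeletal bond is cut. C3–H of **8** is exchanged for C3–CHO, which gives the cyclohex‑1‑ene‑1‑carbaldehyde **7**.
- Against the neighbours: a ring ketone at C4 could come from a double Michael annulation, but turning C4=O into C3=C4 poses a C3‑versus‑C5 regiochemistry problem. A carboxyl on C3 would need a vinylic decarboxylation. A formyl group on an sp2 carbon leaves as CO in one step, with the double bond staying where it is.
- **7** is not smaller than **8**, but it has a retron that **8** lacks.
- Asked of the forward reaction: a Tsuji–Wilkinson decarbonylation that does not move C3=C4 and leaves the enones and phenols alone.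

**7 ⇒ 3 + 4.** The bonds C1–C2 and C3=C4 (σ and π) are cut.
- Against the cut C1–C2/C5–C6 (Diels–Alder): here the stereo‑determining event is at the β‑carbon of an iminium ion, not at a diene terminus far from any catalyst.
- Against cutting C1–C2 alone (allylic alkylation): here the ring closes in the same operation.
- The precursors are the achiral, acyclic aldehyde **3** and commercial (E)‑3,4‑dimethoxycinnamaldehyde **4**. The ring, the quaternary carbon, the stereocentre and the alkene all arise in one step.
- Asked of the forward reaction: an amine‑catalysed Michael addition of the diketone carbon of **3** to the iminium ion of **4** with control of C2, ahead of any enamine chemistry of the aldehyde of **3**. The resulting enamine must then condense with the tethered aldehyde.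

**3 ⇒ 1 + 2.** The bond C1–C6 is cut: conjugate addition of curcumin **1** to acrolein **2**.
- Against C‑alkylation of **1** with a 3‑halopropanal acetal: curcumin alkylates poorly with unactivated halides (O‑alkylation, dialkylation) but is a soft Michael donor at C4, and the aldehyde arrives unprotected.
- Both **1** and **2** are commodity chemicals.
- Asked of the forward reaction: mono‑addition at carbon, not at phenol oxygen.

## Roads not taken

**Alternative 1:** Diels–Alder, the most obvious road.
- Cut: C1–C2 and C5–C6.
- Forward key step: Knoevenagel condensation of **1** with formaldehyde to the fleeting 4‑methylenecurcumin A1, then [4+2] cycloaddition with (E)‑1‑(3,4‑dimethoxyphenyl)buta‑1,3‑diene A2 under a chiral Lewis acid.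
- Why the chosen plan is better:
  - A1 has two identical acyl groups and a CH2 terminus, so its π‑faces are equivalent on a C2‑symmetric chelating metal. The stereocentre forms on the diene carbon, and the catalyst would have to control which way the diene lies, far from its chiral pocket.
  - A1 is also a 1‑oxadiene. Addition of the terminal vinyl group of A2 gives the racemate of dihydropyran A5 (alternative 3), which reaches the target skeleton by [3,3] shift without catalyst control.
  - A1 is a strong Michael acceptor towards **1** itself.

**Alternative 2:** Allylic alkylation plus metathesis.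
- Cut: C1–C2 and C3=C4.
- Forward key step: iridium‑catalysed, branched‑selective allylic alkylation of a 2‑(but‑3‑enyl)malonate with a 3,4‑dimethoxycinnamyl carbonate to give the diene A3, then ring‑closing metathesis to the cyclohexene diester A4.
- Why the chosen plan is better:
  - A4 still needs both esters turned into feruloyl arms (bis‑β‑ketophosphonate, double Horner–Wadsworth–Emmons reaction with protected vanillin, deprotection). The first of these is an addition to a neopentyl diester next to the aryl‑bearing carbon.
  - A curcumin‑based version avoids this and is kept as the fallback, but it takes five steps and two precious‑metal catalysts, and closes the ring in a separate operation.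
  - The chosen plan forms C1–C2, C3–C4 and the alkene in one metal‑free operation, three steps from curcumin.

**Alternative 3:** Claisen relay through a dihydropyran.
- Cut: C1–C2, with oxygen reconnected to C4 (retro‑Claisen). The precursor is the 2‑styryl‑3,4‑dihydro‑2H‑pyran A5.
- Forward key step: thermal [3,3] shift through a boat transition state, which should carry the (S) C–O stereocentre of A5 over to (R)‑C2 of **8**.
- Why the chosen plan is better:
  - A5 is an isomer of **8**, so the key step simplifies nothing.
  - Enantioenriched A5 needs the carbinol A6 (asymmetric ketone reduction), C‑alkylation of **1** with this unactivated iodide (curcumin's weakest reaction) and a cyclodehydration.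
  - The C–O bond of A5 joins a diketonate leaving group to a carbon that is allylic and conjugated to an electron‑rich styrene. Heterolysis to an achiral zwitterion competes with the concerted shift and would lose the stereochemistry.

Key step: step 2

Assumptions: curcumin **1** is used as the pure compound, free of its demethoxy congeners. **1** and **3** are written as diketo tautomers, although they equilibrate with enol forms (and, for **3**, a cyclic hemiacetal). The sense of induction in step 2 is taken from the accepted face‑shielding model for diarylprolinol silyl ether iminium ions.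

## Steps

Step 1
Reactants: 1 curcumin, (1E,6E)‑1,7‑bis(4‑hydroxy‑3‑methoxyphenyl)hepta‑1,6‑diene‑3,5‑dione; 2 acrolein (prop‑2‑enal)
Product: 3 4‑(3‑oxopropyl)curcumin, (6E)‑7‑(4‑hydroxy‑3‑methoxyphenyl)‑4‑[(2E)‑3‑(4‑hydroxy‑3‑methoxyphenyl)prop‑2‑enoyl]‑5‑oxohept‑6‑enal
Conditions: 2 (1.05 equiv), Et3N (0.1 equiv), THF, 0 °C → rt
Reagents that add atoms: none
Why: Michael addition of the most acidic site of 1 (the diketone C4–H, more acidic than the phenols) to acrolein; the soft diketonate adds through carbon, and no stereocentre is formed.

Step 2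
Reactants: 3 4‑(3‑oxopropyl)curcumin; 4 (E)‑3‑(3,4‑dimethoxyphenyl)prop‑2‑enal (3,4‑dimethoxycinnamaldehyde)
Product: 7 (6S)‑6‑(3,4‑dimethoxyphenyl)‑5,5‑bis[(2E)‑3‑(4‑hydroxy‑3‑methoxyphenyl)prop‑2‑enoyl]cyclohex‑1‑ene‑1‑carbaldehyde, via the catalyst‑bound (E)‑enamine of the (R)‑configured Michael adduct 5 (not isolated), via the aldol adduct (6R)‑6‑(3,4‑dimethoxyphenyl)‑2‑hydroxy‑5,5‑bis[(2E)‑3‑(4‑hydroxy‑3‑methoxyphenyl)prop‑2‑enoyl]cyclohexane‑1‑carbaldehyde 6 (not isolated)
Conditions: 4 (1.5 equiv), (R)‑α,α‑diphenylprolinol trimethylsilyl ether (20 mol%), PhCO2H (20 mol%), CH2Cl2–EtOH 9:1, rt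
Reagents that add atoms: none
Why: Condensation of 4 with the catalyst gives the (E),s‑trans iminium ion, in which the CPh2OSiMe3 group covers one face of the β‑carbon (the future C2). The diketone carbon of 3 (C1, as enol or enolate) adds to the open face in an intermolecular Michael addition that forms C1–C2 and sets C2; by the shielding model the (R)‑catalyst should give the configuration drawn, which is (R) in 8 and (S) in 7 only because the formyl group raises the CIP rank of C3. The adduct is formed as enamine 5, nucleophilic at C3, and closes the carbocycle by a 6‑(enolexo)‑exo‑trig aldol addition to the tethered aldehyde carbon C4 to give 6; E1cB loss of water through the enamine and hydrolysis then release 7 and the catalyst. The closest known reaction type is the amine‑catalysed iminium–enamine Michael/aldol‑condensation cascade that joins an enal and a formyl‑tethered carbon acid (nitroalkane or malonate) into a cyclohex‑1‑ene‑ or cyclopent‑1‑ene‑carbaldehyde. C1 becomes quaternary but is no stereocentre (two identical acyl groups), and the stereocentres at C3 and C4 of 6 are erased by the dehydration. The step needs chemoselectivity (diketone carbon before aldehyde enamine as donor, iminium ion before feruloyl arm as acceptor); this should follow from the acidity of the 1,3‑diketone, the LUMO lowering in the iminium ion and the deactivation of the arms by their para‑hydroxy groups. The regiochemistry of ring closure is fixed because the Michael event itself delivers the enamine at C3, and the condensation takes C3 to sp2, which shuts off retro‑Michael loss of the stereocentre.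

Step 3
Reactants: 7 (6S)‑6‑(3,4‑dimethoxyphenyl)‑5,5‑bis[(2E)‑3‑(4‑hydroxy‑3‑methoxyphenyl)prop‑2‑enoyl]cyclohex‑1‑ene‑1‑carbaldehyde
Product: 8 CNP0213153.1, (2E,2′E)‑1,1′‑[(2R)‑2‑(3,4‑dimethoxyphenyl)cyclohex‑3‑ene‑1,1‑diyl]bis[3‑(4‑hydroxy‑3‑methoxyphenyl)prop‑2‑en‑1‑one]
Conditions: RhCl(PPh3)3 (1.1 equiv), degassed PhMe, 110 °C
Reagents that add atoms: none
Why: Tsuji–Wilkinson decarbonylation: oxidative addition of the formyl C–H bond to Rh(I), CO de‑insertion and C–H reductive elimination at the sp2 carbon, which leaves C3=C4 in place and does not touch C2. The reagent is stoichiometric because RhCl(CO)(PPh3)2 does not turn over at this temperature.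

## Compound list

```
1 | curcumin, (1E,6E)-1,7-bis(4-hydroxy-3-methoxyphenyl)hepta-1,6-diene-3,5-dione | COc1cc(/C=C/C(=O)CC(=O)/C=C/c2ccc(O)c(OC)c2)ccc1O | starting material
2 | acrolein (prop-2-enal) | C=CC=O | starting material
3 | 4-(3-oxopropyl)curcumin, (6E)-7-(4-hydroxy-3-methoxyphenyl)-4-[(2E)-3-(4-hydroxy-3-methoxyphenyl)prop-2-enoyl]-5-oxohept-6-enal | COc1cc(/C=C/C(=O)C(CCC=O)C(=O)/C=C/c2ccc(O)c(OC)c2)ccc1O | intermediate
4 | (E)-3-(3,4-dimethoxyphenyl)prop-2-enal | COc1ccc(/C=C/C=O)cc1OC | starting material
5 | (E)-enamine of the (R)-configured Michael adduct with (R)-alpha,alpha-diphenylprolinol trimethylsilyl ether | O=CCCC(C(=O)/C=C/c1ccc(O)c(OC)c1)(C(=O)/C=C/c1ccc(O)c(OC)c1)[C@H](/C=C/N1CCC[C@@H]1C(O[Si](C)(C)C)(c1ccccc1)c1ccccc1)c1ccc(OC)c(OC)c1 | intermediate (not isolated)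
6 | (6R)-6-(3,4-dimethoxyphenyl)-2-hydroxy-5,5-bis[(2E)-3-(4-hydroxy-3-methoxyphenyl)prop-2-enoyl]cyclohexane-1-carbaldehyde (aldol adduct, either configuration at C1 and C2, drawn free of the catalyst) | COc1cc(/C=C/C(=O)C2(C(=O)/C=C/c3ccc(O)c(OC)c3)CCC(O)C(C=O)[C@@H]2c2ccc(OC)c(OC)c2)ccc1O | intermediate (not isolated)
7 | (6S)-6-(3,4-dimethoxyphenyl)-5,5-bis[(2E)-3-(4-hydroxy-3-methoxyphenyl)prop-2-enoyl]cyclohex-1-ene-1-carbaldehyde | COc1cc(/C=C/C(=O)C2(C(=O)/C=C/c3ccc(O)c(OC)c3)CCC=C(C=O)[C@@H]2c2ccc(OC)c(OC)c2)ccc1O | intermediate
8 | CNP0213153.1, (2E,2'E)-1,1'-[(2R)-2-(3,4-dimethoxyphenyl)cyclohex-3-ene-1,1-diyl]bis[3-(4-hydroxy-3-methoxyphenyl)prop-2-en-1-one] | COc1cc(/C=C/C(=O)C2(C(=O)/C=C/c3ccc(O)c(OC)c3)CCC=C[C@@H]2c2ccc(OC)c(OC)c2)ccc1O | target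
```

## Step count and least certain steps

Total step count: 3. Longest linear sequence: 3 steps (1 → 3 → 7 → 8).

**Step 2 (key step).**
- What may go wrong: the intermolecular Michael addition is the slow event, since a fully substituted diketone carbon must add to an electron‑rich iminium ion. Meanwhile the free aldehyde of 3 can enter enamine chemistry of its own (self‑aldol, conjugate addition to a feruloyl arm, cross‑Michael addition through C5), 3 can lose acrolein by retro‑Michael reaction, and an uncatalysed background addition would lower the enantiomeric purity.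
- Fallback (sets out from 1 and 4, returns at 8): C1–C2 is made while C1 is still a tertiary diketone carbon, by iridium‑catalysed allylic alkylation, and the ring is closed by metathesis, so no formyl group is introduced. Luche reduction of 4 gives (E)‑3‑(3,4‑dimethoxyphenyl)prop‑2‑en‑1‑ol F1, and methyl chloroformate/pyridine turns it into (E)‑3‑(3,4‑dimethoxyphenyl)allyl methyl carbonate F2. Branched‑selective allylic alkylation of 1 with F2 ([Ir(cod)Cl]2, a BINOL‑derived phosphoramidite with a bis(1‑phenylethyl)amino group in the enantiomer that gives the configuration drawn, THF) gives 4‑[(1S)‑1‑(3,4‑dimethoxyphenyl)prop‑2‑en‑1‑yl]curcumin F3; the curcumin enol is more acidic and softer than the phenols. Michael addition of F3 to 2 (Et3N cat.) gives the quaternary aldehyde F4, Wittig methylenation (Ph3P=CH2, in excess to cover the two phenols) gives the diene F5, and ring‑closing metathesis (second‑generation ruthenium benzylidene catalyst, CH2Cl2, 40 °C) closes C3=C4 and gives 8.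

**Step 3.**
- What may go wrong: slow oxidative addition into a hindered, conjugated formyl C–H bond next to the aryl‑bearing carbon. On prolonged heating, rhodium hydride species may move C3=C4 towards C2 (conjugation with the aryl ring and loss of the stereocentre) or engage an enone arm (hydroacylation, reduction).
- Fallback (sets out from 3, returns at 8): the formyl group is never put on. Wittig methylenation of 3 (excess Ph3P=CH2; the diketonate formed first protects against retro‑Michael loss of acrolein) gives 4‑(but‑3‑en‑1‑yl)curcumin F6. Iridium‑catalysed allylic alkylation of F6 with the carbonate F2 (conditions as above) forms C1–C2 and the quaternary carbon in one event and gives the diene F5; phenoxide O‑allylation is the competing process here. Ring‑closing metathesis then gives 8.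

**Step 1.**
- What may go wrong: over‑reaction, namely a second Michael addition to give the 4,4‑bis(3‑oxopropyl) compound, oxa‑Michael addition of a phenol, Knoevenagel condensation of the new aldehyde with unreacted 1, polymerisation of acrolein, and retro‑Michael loss of acrolein from 3 on purification.
- Fallback (sets out from 2, returns at 3): the substituted curcumin is built from a pre‑alkylated diketone, with acetylacetone and vanillin as additional commercial materials. Addition of HBr to 2 followed by acetalisation (MeOH, HC(OMe)3) gives 3‑bromo‑1,1‑dimethoxypropane F7. C‑alkylation of acetylacetone with F7 (K2CO3, NaI, acetone) gives 3‑(3,3‑dimethoxypropyl)pentane‑2,4‑dione F8. Boron‑templated double aldol condensation of F8 with vanillin (B2O3, B(OnBu)3, n‑BuNH2, EtOAc, 70 °C), then warm dilute HCl, which also hydrolyses the acetal, gives 3.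

## Further compounds

```
F1 | step 2 | (E)-3-(3,4-dimethoxyphenyl)prop-2-en-1-ol | COc1ccc(/C=C/CO)cc1OC
F2 | step 2 | (E)-3-(3,4-dimethoxyphenyl)allyl methyl carbonate | COC(=O)OC/C=C/c1ccc(OC)c(OC)c1
F3 | step 2 | (1E,6E)-4-[(1S)-1-(3,4-dimethoxyphenyl)prop-2-en-1-yl]-1,7-bis(4-hydroxy-3-methoxyphenyl)hepta-1,6-diene-3,5-dione | C=C[C@@H](C(C(=O)/C=C/c1ccc(O)c(OC)c1)C(=O)/C=C/c1ccc(O)c(OC)c1)c1ccc(OC)c(OC)c1
F4 | step 2 | (6E)-4-[(1R)-1-(3,4-dimethoxyphenyl)prop-2-en-1-yl]-7-(4-hydroxy-3-methoxyphenyl)-4-[(2E)-3-(4-hydroxy-3-methoxyphenyl)prop-2-enoyl]-5-oxohept-6-enal | C=C[C@@H](C(CCC=O)(C(=O)/C=C/c1ccc(O)c(OC)c1)C(=O)/C=C/c1ccc(O)c(OC)c1)c1ccc(OC)c(OC)c1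
F5 | step 2 | (1E,6E)-4-(but-3-en-1-yl)-4-[(1R)-1-(3,4-dimethoxyphenyl)prop-2-en-1-yl]-1,7-bis(4-hydroxy-3-methoxyphenyl)hepta-1,6-diene-3,5-dione | C=C[C@@H](C(CCC=C)(C(=O)/C=C/c1ccc(O)c(OC)c1)C(=O)/C=C/c1ccc(O)c(OC)c1)c1ccc(OC)c(OC)c1
F6 | step 3 | 4-(but-3-en-1-yl)curcumin, (1E,6E)-4-(but-3-en-1-yl)-1,7-bis(4-hydroxy-3-methoxyphenyl)hepta-1,6-diene-3,5-dione | COc1cc(/C=C/C(=O)C(CCC=C)C(=O)/C=C/c2ccc(O)c(OC)c2)ccc1O
F7 | step 1 | 3-bromo-1,1-dimethoxypropane | COC(CCBr)OC
F8 | step 1 | 3-(3,3-dimethoxypropyl)pentane-2,4-dione | CC(=O)C(CCC(OC)OC)C(C)=O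
A1 | alternative 1 | 4-methylenecurcumin, (1E,6E)-1,7-bis(4-hydroxy-3-methoxyphenyl)-4-methylidenehepta-1,6-diene-3,5-dione | COc1cc(/C=C/C(=O)C(=C)C(=O)/C=C/c2ccc(O)c(OC)c2)ccc1O
A2 | alternative 1 | (E)-1-(3,4-dimethoxyphenyl)buta-1,3-diene | C=C/C=C/c1ccc(OC)c(OC)c1
A3 | alternative 2 | dimethyl 2-(but-3-en-1-yl)-2-[(1R)-1-(3,4-dimethoxyphenyl)prop-2-en-1-yl]propanedioate | C=C[C@@H](C(CCC=C)(C(=O)OC)C(=O)OC)c1ccc(OC)c(OC)c1
A4 | alternative 2 | dimethyl (2R)-2-(3,4-dimethoxyphenyl)cyclohex-3-ene-1,1-dicarboxylate | COC(=O)C1(C(=O)OC)CCC=C[C@@H]1c1ccc(OC)c(OC)c1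
A5 | alternative 3 | (2E)-1-{(2S)-2-[(E)-2-(3,4-dimethoxyphenyl)ethenyl]-6-[(E)-2-(4-hydroxy-3-methoxyphenyl)ethenyl]-3,4-dihydro-2H-pyran-5-yl}-3-(4-hydroxy-3-methoxyphenyl)prop-2-en-1-one | COc1ccc(/C=C/[C@@H]2CCC(C(=O)/C=C/c3ccc(O)c(OC)c3)=C(/C=C/c3ccc(O)c(OC)c3)O2)cc1OC
A6 | alternative 3 | (1E,3S)-1-(3,4-dimethoxyphenyl)-5-iodopent-1-en-3-ol | ICC[C@H](O)/C=C/c1ccc(OC)c(OC)c1
```
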